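The data stem from a simulated flask for substances that don't exist, and the scatter is random.

**Amounts first.** In the autumn flask, which is the one asked about, uncatalysed product read 56% at 15.0 h. The remainder R, everything not yet uncatalysed product, was therefore 44.0%.

all flasks: starting material 0.80 M

| run | free catalyst | remark | time |
|---|---|---|---|
| autumn | 0.80 mM | the very flask that is asked about, followed so far |  |
| summer | 1.2 mM | run made earlier |  |
| flask | 0.80 mM |  | 3.0 d |

| run | time / h | isomer of the product / % | target / % | uncatalysed product / % | starting material / % |
|---|---|---|---|---|---|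
| autumn | 4.00 | 4 | 8 | 21 | 65 |
| autumn | 8.00 | 6 | 14 | 39 | 45 |
| autumn | 10.0 | 7 | 17 | 42 | 36 |
| autumn | 15.0 | 7 | 16 | 56 | 21 |
| summer | 2.50 | 7 | 8 | 16 | 74 |
| summer | 5.00 | 4 | 14 | 28 | 51 |
| summer | 12.0 | 6 | 22 | 47 | 25 |
| summer | 30.0 | 3 | 17 | 69 | 10 |

(standard deviation of a reading: 2 percentage points)

* the species in which most of what was charged as starting material, at 3.0 d sits (uncatalysed product / starting material / target / isomer of the product)
* the largest share itself, whichever of these holds it, in percent of the starting material charged

**Two times.** In the summer run, R fell from 53.0% at 12.0 h to 31.0% at 30.0 h. Treating this as a pseudo-first-order decay, I read 23.3 h for t_R, the late half-life of the remainder. The autumn flask had 57.0 h left to run, which is 2.45 half-lives. So I reckoned R at 8.05% and uncatalysed product at 91.9%, the largest share. But the autumn readings up to 15.0 h gave a half-life of 12.7 h, shorter. These two half-lives came from different stretches and different charges of free catalyst, 0.80 mM in the autumn flask and 1.2 mM in the summer run, so the lengthening was only a reading and my figure may have leaned high.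

**The forecast.** The forecast gave uncatalysed product at 85%, lower than my figure, and noted: “The range allows for target decay stalling or continuing.”

**The result.** At 3.0 d the flask held uncatalysed product at 88.5%.

    starting material + free catalyst ⇌ target + free catalyst, rate k1*[starting material]*[free catalyst] forward; the back reaction follows from the equilibrium constant (K = 0.980, k = 0.0110 M⁻¹ s⁻¹)
    starting material + free catalyst ⇌ isomer of the product + free catalyst, rate k2*[starting material]*[free catalyst] forward; the back reaction follows from the equilibrium constant (K = 0.110, k = 0.00820 M⁻¹ s⁻¹)
    free catalyst + target → spent catalyst (k = 8.80 × 10⁻⁶ M⁻¹ s⁻¹)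
    free catalyst + target ⇌ idle complex (K = 1.00 M⁻¹, k = 7.80 × 10⁻⁵ M⁻¹ s⁻¹)
    starting material → uncatalysed product (k = 2.10 × 10⁻⁵ s⁻¹)

**Waiting longer.** The flask's R of 11.5%, held against the reading at 15.0 h, gives an average half-life up to 3.0 d of 29.4 h, longer than t_R. For the neighbouring flask left until 5.0 d, t_R carried on from there gave R as 2.76%. The R of that flask was 5.03%, a half-life of 40.2 h over those days, with uncatalysed product at 94.9%.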